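**Plan**

- Target: [(2R,3S,4S)-4-(3,4-dimethoxybenzyl)-2-(3,4,5-trimethoxyphenyl)oxolan-3-yl]methanol, with oxolane ring O1–C2–C3–C4–C5, aryl at C2 trans to the CH2OH at C3, and CH2OH at C3 cis to the benzyl at C4.
- First cut: ring bond C2–C3. C2 is the only carbon that is both benzylic to the trimethoxyphenyl ring and bonded to ring oxygen O1, so it can be metalated. C3 carries CH2OH, which is the opened form of an oxirane spanning C3 and that exocyclic CH2. The precursor is therefore an acyclic 3,4,5-trimethoxybenzyl ether of an epoxy alcohol.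
- Further cuts: the O1–CH2Ar ether bond (Williamson), then the C4–CH2Ar bond (benzylation of a malate enolate).
- Forward: malate benzylation, reduction to a triol, 1,2-acetonide, etherification of the remaining primary OH, release of the diol, oxirane formation, ring closure. The oxolane is the only ring that stays; the dioxolane and the oxirane are temporary.
- Stereochemistry: the malate carbinol carbon (chiral pool) becomes C3 and directs C4 in the chelated dianion alkylation (anti). C3 is inverted in the ring closure, which turns anti into 3,4-cis. C2 arises in the ring closure, trans to the C3 arm.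

Key step: step 7

Assumption: the target SMILES is read as the (2R,3S,4S) isomer; dimethyl (R)-malate and the two benzylic halides are taken as purchasable.

**Route**

Step 1
Reactants: 1 dimethyl (R)-malate; 2 3,4-dimethoxybenzyl bromide
Product: 4 dimethyl (2R,3S)-3-(3,4-dimethoxybenzyl)-2-hydroxybutanedioate, via dilithium alkoxide-enolate 3 (not isolated)
Conditions: LiN(SiMe3)2 (2.2 equiv), THF, −78 to −20 °C; 2, −78 °C to rt; aq. NH4Cl
Reagents that add atoms: none
Why: Fráter–Seebach alkylation, in which the dilithium alkoxide-enolate is held in a six-membered chelate and the benzylic bromide should add to the enolate face anti to the ester group on the carbinol carbon, setting the anti (2R,3S) relationship.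

Step 2
Reactants: 4 dimethyl (2R,3S)-3-(3,4-dimethoxybenzyl)-2-hydroxybutanedioate
Product: 5 (2R,3R)-3-(3,4-dimethoxybenzyl)butane-1,2,4-triol
Conditions: LiAlH4, THF, 0 °C to reflux; aq. NaOH work-up
Reagents that add atoms: none
Why: Hydride reduction of both esters to primary alcohols, which touches neither stereocentre.

Step 3
Reactants: 5 (2R,3R)-3-(3,4-dimethoxybenzyl)butane-1,2,4-triol
Product: 6 (2R)-2-[(4R)-2,2-dimethyl-1,3-dioxolan-4-yl]-3-(3,4-dimethoxyphenyl)propan-1-ol
Conditions: 2,2-dimethoxypropane, TsOH·H2O (cat.), acetone, rt; Et3N quench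
Reagents that add atoms: 2,2-dimethoxypropane, COC(C)(C)OC
Why: Thermodynamic ketalisation, in which an isopropylidene ketal should prefer the five-membered dioxolane on the terminal 1,2-diol over the six-membered alternative and so leave only the primary hydroxyl next to the benzyl-bearing carbon free.

Step 4
Reactants: 6 (2R)-2-[(4R)-2,2-dimethyl-1,3-dioxolan-4-yl]-3-(3,4-dimethoxyphenyl)propan-1-ol; 7 3,4,5-trimethoxybenzyl chloride
Product: 8 (4R)-4-[(2R)-1-(3,4-dimethoxyphenyl)-3-[(3,4,5-trimethoxybenzyl)oxy]propan-2-yl]-2,2-dimethyl-1,3-dioxolane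
Conditions: NaH, Bu4NI (cat.), THF/DMF, 0 °C to rt
Reagents that add atoms: none
Why: Williamson etherification of a primary alkoxide with a reactive benzylic chloride under iodide catalysis.

Step 5
Reactants: 8 (4R)-4-[(2R)-1-(3,4-dimethoxyphenyl)-3-[(3,4,5-trimethoxybenzyl)oxy]propan-2-yl]-2,2-dimethyl-1,3-dioxolane
Product: 9 (2R,3R)-3-(3,4-dimethoxybenzyl)-4-[(3,4,5-trimethoxybenzyl)oxy]butane-1,2-diol
Conditions: AcOH/H2O (4:1), 40 °C
Reagents that add atoms: none
Why: Mild acid hydrolysis of the isopropylidene ketal, under which the benzylic ether and the aryl methyl ethers should persist.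

Step 6
Reactants: 9 (2R,3R)-3-(3,4-dimethoxybenzyl)-4-[(3,4,5-trimethoxybenzyl)oxy]butane-1,2-diol
Product: 11 (2R)-2-[(2R)-1-(3,4-dimethoxyphenyl)-3-[(3,4,5-trimethoxybenzyl)oxy]propan-2-yl]oxirane, via primary monotosylate 10 (not isolated)
Conditions: TsCl, Et3N, Bu2SnO (cat.), CH2Cl2, 0 °C to rt; then K2CO3, MeOH, rt
Reagents that add atoms: none
Why: Tin-acetal-catalysed sulfonylation of the primary hydroxyl followed by intramolecular Williamson closure (3-exo-tet) by the secondary alkoxide, which leaves the C–O bond of the stereocentre intact and so retains its configuration.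

Step 7
Reactants: 11 (2R)-2-[(2R)-1-(3,4-dimethoxyphenyl)-3-[(3,4,5-trimethoxybenzyl)oxy]propan-2-yl]oxirane
Product: 13 [(2R,3S,4S)-4-(3,4-dimethoxybenzyl)-2-(3,4,5-trimethoxyphenyl)oxolan-3-yl]methanol, via potassium benzylic carbanion 12 (not isolated)
Conditions: LiN(iPr)2/KOtBu (1:1, 2.5 equiv), THF, −78 to −50 °C; aq. NH4Cl
Reagents that add atoms: none
Why: The mixed lithium–potassium amide should remove the proton at the one carbon that is both benzylic and alpha to the ether oxygen, and the resulting alpha-alkoxybenzyl potassium species 12 attacks the internal oxirane carbon in SN2 fashion, the oxygen leaving onto the exocyclic CH2 so that the free CH2OH appears on work-up. The closest known reaction type is the base-promoted isomerisation of benzyl epoxyalkyl ethers to 2-aryl oxetanes and oxolanes bearing a hydroxyalkyl group, the ether counterpart of the Stork epoxynitrile cyclisation. The oxolane closes in the 5-exo-tet mode, preferred over 6-endo attack at the terminal oxirane carbon because only the exo path allows collinear backside approach within the short O–CH2–CH tether. C3 is inverted stereospecifically, its configuration coming from the oxirane and hence from the malate carbinol, which converts the anti relationship of step 1 into the cis C3/C4 relationship. C2 is new: the planar, configurationally labile benzylic carbanion should react through the envelope transition state that keeps the aryl group pseudo-equatorial and anti to the oxirane CH2–O arm, giving 2,3-trans, since the alternative is the all-cis oxolane. The selectivity needed is benzylic metalation over ring metalation ortho to methoxy and over base-induced isomerisation of the oxirane to an allylic alcohol; an amide base in place of an alkyllithium, the coordinating ether oxygen and the low temperature are relied on for this, and the irreversible ring closure should consume the anion before a 1,2-Wittig shift can occur.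

**Compound list**

1 | dimethyl (R)-malate | COC(=O)C[C@@H](O)C(=O)OC | starting material
2 | 3,4-dimethoxybenzyl bromide | COc1ccc(CBr)cc1OC | starting material
3 | dilithium alkoxide-enolate of dimethyl (R)-malate | [Li+].[Li+].COC([O-])=C[C@@H]([O-])C(=O)OC | intermediate
4 | dimethyl (2R,3S)-3-(3,4-dimethoxybenzyl)-2-hydroxybutanedioate | COc1ccc(C[C@H](C(=O)OC)[C@@H](O)C(=O)OC)cc1OC | intermediate
5 | (2R,3R)-3-(3,4-dimethoxybenzyl)butane-1,2,4-triol | COc1ccc(C[C@H](CO)[C@@H](O)CO)cc1OC | intermediate
6 | (2R)-2-[(4R)-2,2-dimethyl-1,3-dioxolan-4-yl]-3-(3,4-dimethoxyphenyl)propan-1-ol | COc1ccc(C[C@H](CO)[C@@H]2COC(C)(C)O2)cc1OC | intermediate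
7 | 3,4,5-trimethoxybenzyl chloride | COc1cc(CCl)cc(OC)c1OC | starting material
8 | (4R)-4-[(2R)-1-(3,4-dimethoxyphenyl)-3-[(3,4,5-trimethoxybenzyl)oxy]propan-2-yl]-2,2-dimethyl-1,3-dioxolane | COc1ccc(C[C@H](COCc2cc(OC)c(OC)c(OC)c2)[C@@H]3COC(C)(C)O3)cc1OC | intermediate
9 | (2R,3R)-3-(3,4-dimethoxybenzyl)-4-[(3,4,5-trimethoxybenzyl)oxy]butane-1,2-diol | COc1ccc(C[C@H](COCc2cc(OC)c(OC)c(OC)c2)[C@@H](O)CO)cc1OC | intermediate
10 | (2R,3R)-3-(3,4-dimethoxybenzyl)-2-hydroxy-4-[(3,4,5-trimethoxybenzyl)oxy]butyl 4-methylbenzenesulfonate | COc1ccc(C[C@H](COCc2cc(OC)c(OC)c(OC)c2)[C@@H](O)COS(=O)(=O)c2ccc(C)cc2)cc1OC | intermediate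
11 | (2R)-2-[(2R)-1-(3,4-dimethoxyphenyl)-3-[(3,4,5-trimethoxybenzyl)oxy]propan-2-yl]oxirane | COc1ccc(C[C@H](COCc2cc(OC)c(OC)c(OC)c2)[C@@H]3CO3)cc1OC | intermediate
12 | potassium alpha-alkoxybenzyl carbanion of 11 | [K+].COc1ccc(C[C@H](CO[CH-]c2cc(OC)c(OC)c(OC)c2)[C@@H]3CO3)cc1OC | intermediate
13 | [(2R,3S,4S)-4-(3,4-dimethoxybenzyl)-2-(3,4,5-trimethoxyphenyl)oxolan-3-yl]methanol | COc1ccc(C[C@@H]2CO[C@@H](c3cc(OC)c(OC)c(OC)c3)[C@@H]2CO)cc1OC | target

**Summary**

Total step count: 7. Longest linear sequence: 7 steps, from dimethyl (R)-malate.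

Steps most likely to fail:

1. Step 7. The base may metalate a methoxy-substituted ring, isomerise the oxirane to an allylic alcohol, or the benzylic anion may undergo a 1,2-Wittig shift, in place of the wanted benzylic deprotonation and ring closure. The fallback keeps the same C2–C3 closure and the same inversion at C3 but uses an easily formed ester enolate and brings in the aryl group last. It sets out from 6 and rejoins the route at 13.
   - Alcohol 6 would be O-alkylated with tert-butyl bromoacetate (NaH, THF) to tert-butyl 2-[(2R)-2-[(4R)-2,2-dimethyl-1,3-dioxolan-4-yl]-3-(3,4-dimethoxyphenyl)propoxy]acetate F1.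
   - Ketal hydrolysis as in step 5 should give tert-butyl 2-[(2R,3R)-2-(3,4-dimethoxybenzyl)-3,4-dihydroxybutoxy]acetate F2.
   - Tosylation as in step 6 should give tert-butyl 2-[(2R,3R)-2-(3,4-dimethoxybenzyl)-3-hydroxy-4-(tosyloxy)butoxy]acetate F3, and K2CO3 in MeOH should close it to tert-butyl 2-[(2R)-3-(3,4-dimethoxyphenyl)-2-[(2R)-oxiran-2-yl]propoxy]acetate F4.
   - LiN(SiMe3)2 (THF, −78 to 0 °C) should then effect 5-exo-tet opening of the oxirane by the alpha-alkoxy ester enolate, giving tert-butyl (3S,4S)-4-(3,4-dimethoxybenzyl)-3-(hydroxymethyl)oxolane-2-carboxylate F5. Its C2 configuration does not matter.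
   - Cleavage of the ester with CF3CO2H in CH2Cl2 should give (3S,4S)-4-(3,4-dimethoxybenzyl)-3-(hydroxymethyl)oxolane-2-carboxylic acid F6.
   - Decarboxylative arylation of F6 with 5-bromo-1,2,3-trimethoxybenzene (Ir[dF(CF3)ppy]2(dtbbpy)PF6, NiCl2·glyme, dtbbpy, Cs2CO3, DMF, blue light) should place the aryl group on the alpha-oxy radical carbon trans to the neighbouring CH2OH arm and give 13.

2. Step 1. C-alkylation of the dianion by the labile, electron-rich benzylic bromide may be sluggish and the facial selectivity incomplete. The fallback sets the same two stereocentres by reagent-controlled epoxidation and stereospecific oxirane opening. It sets out from 2 (with commercial (E)-but-2-ene-1,4-diol) and rejoins the route at 5.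
   - The diol would be monosilylated (t-BuPh2SiCl, imidazole) to (E)-4-[(tert-butyldiphenylsilyl)oxy]but-2-en-1-ol F7.
   - Sharpless asymmetric epoxidation (Ti(OiPr)4, L-(+)-diethyl tartrate, t-BuOOH, 4 Å molecular sieves, CH2Cl2, −20 °C) should give [(2S,3S)-3-{[(tert-butyldiphenylsilyl)oxy]methyl}oxiran-2-yl]methanol F8.
   - Bromide 2 would be converted with Mg in THF into (3,4-dimethoxybenzyl)magnesium bromide F9.
   - With CuI as catalyst, F9 should open F8 at C2 with inversion to the anti product (2R,3R)-4-[(tert-butyldiphenylsilyl)oxy]-2-(3,4-dimethoxybenzyl)butane-1,3-diol F10.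
   - Bu4NF should then free triol 5.

3. Step 3. Ketalisation may also engage the 2,4-diol (six-membered ketal), or the ketal may migrate, so that the wrong primary hydroxyl is left free. The fallback differentiates the two ends at the diester stage. It sets out from 4 and rejoins the route at 6, bypassing 5.
   - The alpha-hydroxy ester of 4 would be reduced chemoselectively (BH3·SMe2, NaBH4 cat., THF) to methyl (2S,3R)-2-(3,4-dimethoxybenzyl)-3,4-dihydroxybutanoate F11.
   - Its only diol would be ketalised at once (2,2-dimethoxypropane, TsOH cat.) to methyl (2S)-2-[(4R)-2,2-dimethyl-1,3-dioxolan-4-yl]-3-(3,4-dimethoxyphenyl)propanoate F12.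
   - LiAlH4 reduction of the remaining ester should give 6.

Further compounds
F1 | step 7 | tert-butyl 2-[(2R)-2-[(4R)-2,2-dimethyl-1,3-dioxolan-4-yl]-3-(3,4-dimethoxyphenyl)propoxy]acetate | COc1ccc(C[C@H](COCC(=O)OC(C)(C)C)[C@@H]2COC(C)(C)O2)cc1OC
F2 | step 7 | tert-butyl 2-[(2R,3R)-2-(3,4-dimethoxybenzyl)-3,4-dihydroxybutoxy]acetate | COc1ccc(C[C@H](COCC(=O)OC(C)(C)C)[C@@H](O)CO)cc1OC
F3 | step 7 | tert-butyl 2-[(2R,3R)-2-(3,4-dimethoxybenzyl)-3-hydroxy-4-(tosyloxy)butoxy]acetate | COc1ccc(C[C@H](COCC(=O)OC(C)(C)C)[C@@H](O)COS(=O)(=O)c2ccc(C)cc2)cc1OC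
F4 | step 7 | tert-butyl 2-[(2R)-3-(3,4-dimethoxyphenyl)-2-[(2R)-oxiran-2-yl]propoxy]acetate | COc1ccc(C[C@H](COCC(=O)OC(C)(C)C)[C@@H]2CO2)cc1OC
F5 | step 7 | tert-butyl (3S,4S)-4-(3,4-dimethoxybenzyl)-3-(hydroxymethyl)oxolane-2-carboxylate | COc1ccc(C[C@@H]2COC(C(=O)OC(C)(C)C)[C@@H]2CO)cc1OC
F6 | step 7 | (3S,4S)-4-(3,4-dimethoxybenzyl)-3-(hydroxymethyl)oxolane-2-carboxylic acid | COc1ccc(C[C@@H]2COC(C(=O)O)[C@@H]2CO)cc1OC
F7 | step 1 | (E)-4-[(tert-butyldiphenylsilyl)oxy]but-2-en-1-ol | OC/C=C/CO[Si](c1ccccc1)(c1ccccc1)C(C)(C)C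
F8 | step 1 | [(2S,3S)-3-{[(tert-butyldiphenylsilyl)oxy]methyl}oxiran-2-yl]methanol | OC[C@@H]1O[C@H]1CO[Si](c1ccccc1)(c1ccccc1)C(C)(C)C
F9 | step 1 | (3,4-dimethoxybenzyl)magnesium bromide | COc1ccc(C[Mg]Br)cc1OC
F10 | step 1 | (2R,3R)-4-[(tert-butyldiphenylsilyl)oxy]-2-(3,4-dimethoxybenzyl)butane-1,3-diol | COc1ccc(C[C@H](CO)[C@@H](O)CO[Si](c2ccccc2)(c2ccccc2)C(C)(C)C)cc1OC
F11 | step 3 | methyl (2S,3R)-2-(3,4-dimethoxybenzyl)-3,4-dihydroxybutanoate | COc1ccc(C[C@H](C(=O)OC)[C@@H](O)CO)cc1OC
F12 | step 3 | methyl (2S)-2-[(4R)-2,2-dimethyl-1,3-dioxolan-4-yl]-3-(3,4-dimethoxyphenyl)propanoate | COc1ccc(C[C@H](C(=O)OC)[C@@H]2COC(C)(C)O2)cc1OC
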